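**Plan**

1. Retrosynthetic cuts: (a) C8–C15′ and C13–C14′ of the bicyclo[3.2.1]octane, a (5+2) retron, give hydroxyquinone 30 and the labdane diene acid 31; (b) C6–C8, a 1,2-aryl-shift retron, gives the 6,7-dehydroabietane 24; (c) C1–C2 and C9–C10 give the acyclic 1,5-enyne 21; (d) C4–C5 (Nicholas reaction) and C7–aryl (Negishi coupling).
2. Forward order: ring C (arene) is bought in; the C5–C7/C10 chain is attached and C5 alkylated; one gold-catalysed event closes ring A (C1–C2) and then ring B (C9–C10); ring B is contracted 6→5 with C7 extruded as the formyl group; C6 is hydroxylated; ring C becomes the hydroxyquinone; the seven-membered ring and its C14 ketone bridge arise in the final (5+2) union.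
3. Enabling feature: in ring A, C1–C3 are bare CH2 groups, C4 is a quaternary gem-dimethyl carbon and C10 a methyl-bearing quaternary carbon bonded to aromatic C9. An alkyne on C4 (C2≡C3) and an isopropenyl group (C1=C10) on C5 therefore form a 1,5-enyne whose 6-endo closure leaves a tertiary C10 cation beside the methoxy-activated C9.
4. Stereochemistry: C5 from (R)-4-benzyloxazolidinone; C10 from C5 in the cascade (trans A/B); C6 by α-face enolate hydroxylation; C8, C13 and C14′ by an α-face, endo (5+2) addition; the four labdane stereocentres and the 12′E alkene come with 31.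

Key step: step 11

Remark: 4-epi-trans-communic acid (31, sold as 4-epicommunic acid) is assumed to be purchasable as the isolated natural product. Diterpene carbons carry abietane numbers; those of the labdane part are primed.

**Route**

Step 1
Reactants: 1 1,2,4-trimethoxybenzene; 2 acetone
Product: 4 2-(2,3,6-trimethoxyphenyl)propan-2-ol, via aryllithium 3 (not isolated)
Conditions: n-BuLi, TMEDA, THF, 0 °C; then acetone, −78 °C to rt; H2O
Reagents that add atoms: none
Why: Directed ortho-lithiation removes the proton flanked by two methoxy groups and the aryllithium adds 1,2 to acetone; no stereocentre is formed.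

Step 2
Reactants: 4 2-(2,3,6-trimethoxyphenyl)propan-2-ol
Product: 5 2-isopropyl-1,3,4-trimethoxybenzene
Conditions: Et3SiH, CF3CO2H, CH2Cl2, 0 °C to rt
Reagents that add atoms: none
Why: Ionic hydrogenation, in which acid ionises the tertiary benzylic alcohol (cation stabilised by two ortho methoxy groups) and the silane delivers hydride.

Step 3
Reactants: 5 2-isopropyl-1,3,4-trimethoxybenzene
Product: 6 1-bromo-3-isopropyl-2,4,5-trimethoxybenzene
Conditions: N-bromosuccinimide, MeCN, 0 °C to rt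
Reagents that add atoms: N-bromosuccinimide, O=C1CCC(=O)N1Br
Why: Electrophilic aromatic bromination should go to the position ortho to one methoxy and para to another, the other free position having only one ortho methoxy group.

Step 4
Reactants: 7 (4R)-4-benzyl-1,3-oxazolidin-2-one; 8 4-bromobutanoyl chloride
Product: 10 (4R)-4-benzyl-3-(4-bromobutanoyl)-1,3-oxazolidin-2-one, via lithium oxazolidinide 9 (not isolated)
Conditions: n-BuLi, THF, −78 °C; then 8, −78 to 0 °C
Reagents that add atoms: none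
Why: N-acylation of the lithiated auxiliary by the acid chloride is much faster than displacement of the primary bromide; the auxiliary stereocentre is untouched.

Step 5
Reactants: 10 (4R)-4-benzyl-3-(4-bromobutanoyl)-1,3-oxazolidin-2-one; 6 1-bromo-3-isopropyl-2,4,5-trimethoxybenzene
Product: 12 (4R)-4-benzyl-3-[4-(3-isopropyl-2,4,5-trimethoxyphenyl)butanoyl]-1,3-oxazolidin-2-one, via alkylzinc bromide 11 (not isolated)
Conditions: Zn dust, LiCl, THF, 50 °C; then 6, Pd(OAc)2 (2 mol %), 2-dicyclohexylphosphino-2′,6′-dimethoxybiphenyl (4 mol %), THF, rt to 40 °C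
Reagents that add atoms: none
Why: Zinc insertion into the primary C–Br bond gives an alkylzinc that tolerates the imide, and Negishi sp3–sp2 coupling on zerovalent palladium joins C7 to the mono-ortho-substituted aryl bromide.

Step 6
Reactants: 13 3-methoxy-3-methylbut-1-yne; 14 Co2(CO)8
Product: 15 hexacarbonyl[μ-(3-methoxy-3-methylbut-1-yne)]dicobalt
Conditions: CH2Cl2, rt, N2
Reagents that add atoms: none
Why: Alkyne complexation with loss of two CO gives the dicobalt complex that serves as precursor of the cobalt-stabilised tertiary propargyl cation (Nicholas reaction).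

Step 7
Reactants: 12 (4R)-4-benzyl-3-[4-(3-isopropyl-2,4,5-trimethoxyphenyl)butanoyl]-1,3-oxazolidin-2-one; 15 hexacarbonyl[μ-(3-methoxy-3-methylbut-1-yne)]dicobalt
Product: 18 (4R)-4-benzyl-3-[(2S)-2-[2-(3-isopropyl-2,4,5-trimethoxyphenyl)ethyl]-3,3-dimethylpent-4-ynoyl]-1,3-oxazolidin-2-one, via boron enolate 16 (not isolated), via dicobalt adduct 17 (not isolated)
Conditions: Bu2BOTf (2.2 equiv), iPr2NEt (1.2 equiv), CH2Cl2, −78 to 0 °C; then 15, −78 to 0 °C; aqueous work-up; then N-methylmorpholine N-oxide, CH2Cl2, rt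
Reagents that add atoms: none
Why: Nicholas reaction of a chiral boron enolate, in which excess Bu2BOTf ionises the complexed tertiary methyl ether and the cation attacks the chelated Z-enolate on the face opposite the benzyl group, forming C4–C5 and setting C5 (2S in the imide) before the amine oxide removes cobalt.

Step 8
Reactants: 18 (4R)-4-benzyl-3-[(2S)-2-[2-(3-isopropyl-2,4,5-trimethoxyphenyl)ethyl]-3,3-dimethylpent-4-ynoyl]-1,3-oxazolidin-2-one
Product: 19 (2S)-2-[2-(3-isopropyl-2,4,5-trimethoxyphenyl)ethyl]-3,3-dimethylpent-4-ynoic acid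
Conditions: LiOH, H2O2, THF/H2O, 0 °C; Na2SO3; then HCl
Reagents that add atoms: hydrogen peroxide, OO
Why: Hydroperoxide cleavage of the N-acyloxazolidinone attacks the exocyclic carbonyl even of α-branched imides and leaves C5 untouched.

Step 9
Reactants: 19 (2S)-2-[2-(3-isopropyl-2,4,5-trimethoxyphenyl)ethyl]-3,3-dimethylpent-4-ynoic acid
Product: 20 (3S)-3-[2-(3-isopropyl-2,4,5-trimethoxyphenyl)ethyl]-4,4-dimethylhex-5-yn-2-one
Conditions: MeLi (3.3 equiv), Et2O, 0 °C to rt; aq. HCl
Reagents that add atoms: methyllithium, [Li]C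
Why: Addition of MeLi to the lithium carboxylate stops at the geminal dialkoxide, so the methyl ketone forms only on quench and C5 cannot epimerise (carboxylic acid to methyl ketone conversion).

Step 10
Reactants: 20 (3S)-3-[2-(3-isopropyl-2,4,5-trimethoxyphenyl)ethyl]-4,4-dimethylhex-5-yn-2-one
Product: 21 (4R)-4-[2-(3-isopropyl-2,4,5-trimethoxyphenyl)ethyl]-3,3,5-trimethylhex-5-en-1-yne
Conditions: Zn, CH2Br2, TiCl4, THF/CH2Cl2, 0 °C to rt
Reagents that add atoms: dibromomethane, BrCBr
Why: Takai–Lombardo methylenation is non-basic and should convert the hindered, enolisable ketone into the isopropenyl group (C1=C10) without epimerising C5.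

Step 11
Reactants: 21 (4R)-4-[2-(3-isopropyl-2,4,5-trimethoxyphenyl)ethyl]-3,3,5-trimethylhex-5-en-1-yne
Product: 22 (5S,10S)-11,12,14-trimethoxyabieta-2,8,11,13-tetraene
Conditions: [Au(NCMe){P(tBu)2(biphenyl-2-yl)}]SbF6 (3 mol %), CH2Cl2, 0 °C to rt
Reagents that add atoms: none
Why: Cationic monovalent gold π-activates the terminal alkyne C2≡C3 and the CH2 terminus (C1) of the isopropenyl group attacks C2 anti to the metal, giving a cyclopropyl gold carbenoid equivalent to a tertiary C10 cation with a C3 vinyl–gold bond; because propargylic C4 is quaternary the usual 1,2-hydrogen-shift exit is closed, so aromatic C9 opens the carbenoid at C10 and rearomatisation with protodeauration at C3 releases 22 and the catalyst. The closest known reaction type is the gold-catalysed 6-endo-dig carbocyclisation of 1,5-enynes in which the developing cation is captured by a tethered electron-rich arene (enyne polycyclisation ending in a Friedel–Crafts step). Ring A closes by 6-endo-dig attack (C1–C2) and ring B by 6-exo-trig attack of C9 on the C1=C10 unit (C9–C10). The new stereocentre C10 is controlled by C5: addition across C1=C10 is anti, and in the chair-like conformer with H5 eclipsing the alkene the alkyne arm (on C4) and the arylethyl arm (C6–C7) lie on opposite faces, so C9 bonds gauche to H5 and the C10 methyl becomes axial (trans A/B junction, 10S). The step needs 6-endo over 5-exo closure, arene capture over proton loss and attack at one arene carbon only; these are secured by the 1,1-disubstituted alkene (charge at tertiary C10, open C2 versus neopentyl C3), the gem-dimethyl group, and C9 being the only unsubstituted, methoxy-activated ring position.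

Step 12
Reactants: 22 (5S,10S)-11,12,14-trimethoxyabieta-2,8,11,13-tetraene
Product: 23 (5S,10S)-11,12,14-trimethoxyabieta-8,11,13-triene
Conditions: H2 (1 atm), Pd/C, EtOAc, rt
Reagents that add atoms: none
Why: Heterogeneous hydrogenation saturates the cis-disubstituted C2=C3 alkene and leaves the arene and both stereocentres untouched.

Step 13
Reactants: 23 (5S,10S)-11,12,14-trimethoxyabieta-8,11,13-triene
Product: 24 (5S,10S)-11,12,14-trimethoxyabieta-6,8,11,13-tetraene
Conditions: DDQ (1.2 equiv), 1,4-dioxane, rt to 50 °C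
Reagents that add atoms: none
Why: Quinone dehydrogenation, in which hydride is abstracted from benzylic C7 (cation stabilised by the para C12 and ortho C14 methoxy groups) and loss of H6 gives the styrene-type C6=C7 bond.

Step 14
Reactants: 24 (5S,10S)-11,12,14-trimethoxyabieta-6,8,11,13-tetraene
Product: 25 (4aS,9R,9aS)-9-(dimethoxymethyl)-7-isopropyl-5,6,8-trimethoxy-1,1,4a-trimethyl-2,3,4,4a,9,9a-hexahydro-1H-fluorene
Conditions: PhI(OH)OTs (1.2 equiv), MeOH, 0 °C to rt
Reagents that add atoms: methanol, CO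
Why: Oxidative ring contraction by trivalent iodine (1,2-aryl shift of semipinacol type): iodination of C6 on the α-face with methanol adding to benzylic C7 puts the C6–I bond antiperiplanar to C7–C8, so C8 migrates to C6 as PhI leaves and C7 is extruded as the dimethyl acetal, with C5 and C10 untouched and C6 set only provisionally.

Step 15
Reactants: 25 (4aS,9R,9aS)-9-(dimethoxymethyl)-7-isopropyl-5,6,8-trimethoxy-1,1,4a-trimethyl-2,3,4,4a,9,9a-hexahydro-1H-fluorene
Product: 26 (4aS,9R,9aS)-7-isopropyl-5,6,8-trimethoxy-1,1,4a-trimethyl-2,3,4,4a,9,9a-hexahydro-1H-fluorene-9-carbaldehyde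
Conditions: 1 M aq. HCl, THF, rt
Reagents that add atoms: water, O
Why: Acid-catalysed acetal hydrolysis; any epimerisation at C6 is harmless because C6 is planarised in the next step.

Step 16
Reactants: 26 (4aS,9R,9aS)-7-isopropyl-5,6,8-trimethoxy-1,1,4a-trimethyl-2,3,4,4a,9,9a-hexahydro-1H-fluorene-9-carbaldehyde
Product: 28 (4aS,9R,9aS)-9-hydroxy-7-isopropyl-5,6,8-trimethoxy-1,1,4a-trimethyl-2,3,4,4a,9,9a-hexahydro-1H-fluorene-9-carbaldehyde, via potassium enolate 27 (not isolated)
Conditions: KN(SiMe3)2, THF, −78 °C; then 2-(phenylsulfonyl)-3-phenyloxaziridine, −78 °C; AcOH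
Reagents that add atoms: 2-(phenylsulfonyl)-3-phenyloxaziridine, O=S(=O)(c1ccccc1)N1OC1c1ccccc1
Why: Enolate oxidation with an N-sulfonyloxaziridine should occur on the α-face of the exocyclic aldehyde enolate, anti to the axial C19 and C20 methyl groups, setting C6 with OH α and CHO β.

Step 17
Reactants: 28 (4aS,9R,9aS)-9-hydroxy-7-isopropyl-5,6,8-trimethoxy-1,1,4a-trimethyl-2,3,4,4a,9,9a-hexahydro-1H-fluorene-9-carbaldehyde
Product: 29 (4aS,9R,9aS)-9-hydroxy-7-isopropyl-6-methoxy-1,1,4a-trimethyl-5,8-dioxo-2,3,4,4a,5,8,9,9a-octahydro-1H-fluorene-9-carbaldehyde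
Conditions: (NH4)2Ce(NO3)6 (2.5 equiv), MeCN/H2O, 0 °C, short contact time
Reagents that add atoms: water, O
Why: Oxidative demethylation by tetravalent cerium converts the para-related C11 and C14 methoxy groups into the p-quinone by fast electron transfer from the arene, which should outrun cleavage of the tertiary α-hydroxy aldehyde at 0 °C, and leaves the C12 methoxy group as a vinylogous ester.

Step 18
Reactants: 29 (4aS,9R,9aS)-9-hydroxy-7-isopropyl-6-methoxy-1,1,4a-trimethyl-5,8-dioxo-2,3,4,4a,5,8,9,9a-octahydro-1H-fluorene-9-carbaldehyde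
Product: 30 (4aS,9R,9aS)-6,9-dihydroxy-7-isopropyl-1,1,4a-trimethyl-5,8-dioxo-2,3,4,4a,5,8,9,9a-octahydro-1H-fluorene-9-carbaldehyde
Conditions: 0.2 M aq. NaOH, THF, 0 °C; then 1 M HCl
Reagents that add atoms: sodium hydroxide, [Na+].[OH-]
Why: Addition–elimination of hydroxide at C12 (vinylogous ester saponification) gives the 2-hydroxy-1,4-quinone, and cold, brief exposure should spare the α-ketol unit.

Step 19
Reactants: 30 (4aS,9R,9aS)-6,9-dihydroxy-7-isopropyl-1,1,4a-trimethyl-5,8-dioxo-2,3,4,4a,5,8,9,9a-octahydro-1H-fluorene-9-carbaldehyde; 31 4-epi-trans-communic acid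
Product: 32 target CNP0124601.1
Conditions: BF3·OEt2 (20 mol %), CH2Cl2, −40 to −10 °C
Reagents that add atoms: none
Why: Perezone-type cationic (5+2) cycloaddition, in which Lewis-acid chelation at O11/O12 turns C8–C9–C11–C12–C13 into a 2-oxy-pentadienyl cation, the diene terminus C15′ bonds to C8 on the α-face (opposite the C20 methyl and the β-formyl group), enol carbon C13 closes onto C14′ of the resulting allyl cation in the endo mode (diene residue under the C11/C12 bridge), and proton loss leaves the C11 enol, the C12 ketone and C14 as the bridging ketone.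

**Compound list**

1 | 1,2,4-trimethoxybenzene | COc1ccc(OC)c(OC)c1 | starting material
2 | acetone | CC(C)=O | starting material
3 | (2,3,6-trimethoxyphenyl)lithium | [Li]c1c(OC)c(OC)ccc1OC | intermediate (not isolated)
4 | 2-(2,3,6-trimethoxyphenyl)propan-2-ol | CC(C)(O)c1c(OC)c(OC)ccc1OC | intermediate
5 | 2-isopropyl-1,3,4-trimethoxybenzene | CC(C)c1c(OC)c(OC)ccc1OC | intermediate
6 | 1-bromo-3-isopropyl-2,4,5-trimethoxybenzene | CC(C)c1c(OC)c(OC)cc(Br)c1OC | intermediate
7 | (4R)-4-benzyl-1,3-oxazolidin-2-one | O=C1OC[C@@H](Cc2ccccc2)N1 | starting material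
8 | 4-bromobutanoyl chloride | O=C(Cl)CCCBr | starting material
9 | lithium salt of 7 | O=C1OC[C@@H](Cc2ccccc2)N1[Li] | intermediate (not isolated)
10 | (4R)-4-benzyl-3-(4-bromobutanoyl)-1,3-oxazolidin-2-one | O=C1OC[C@@H](Cc2ccccc2)N1C(=O)CCCBr | intermediate
11 | {4-[(4R)-4-benzyl-2-oxo-1,3-oxazolidin-3-yl]-4-oxobutyl}zinc bromide | O=C1OC[C@@H](Cc2ccccc2)N1C(=O)CCC[Zn]Br | intermediate (not isolated)
12 | (4R)-4-benzyl-3-[4-(3-isopropyl-2,4,5-trimethoxyphenyl)butanoyl]-1,3-oxazolidin-2-one | O=C1OC[C@@H](Cc2ccccc2)N1C(=O)CCCc1cc(OC)c(OC)c(C(C)C)c1OC | intermediate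
13 | 3-methoxy-3-methylbut-1-yne | COC(C)(C)C#C | starting material
14 | octacarbonyldicobalt, Co2(CO)8 | O=C=[Co](=C=O)(=C=O)(=C=O)[Co](=C=O)(=C=O)(=C=O)=C=O | starting material
15 | hexacarbonyl[μ-(3-methoxy-3-methylbut-1-yne)]dicobalt | COC(C)(C)C12C3[Co]1(=C=O)(=C=O)(=C=O)[Co]23(=C=O)(=C=O)=C=O | intermediate
16 | dibutylboron Z-enolate of 12 | O=C1OC[C@@H](Cc2ccccc2)N1/C(OB(CCCC)CCCC)=C/CCc1cc(OC)c(OC)c(C(C)C)c1OC | intermediate (not isolated)
17 | hexacarbonyldicobalt complex of 18 | O=C1OC[C@@H](Cc2ccccc2)N1C(=O)[C@@H](CCc1cc(OC)c(OC)c(C(C)C)c1OC)C(C)(C)C12C3[Co]1(=C=O)(=C=O)(=C=O)[Co]23(=C=O)(=C=O)=C=O | intermediate (not isolated)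
18 | (4R)-4-benzyl-3-[(2S)-2-[2-(3-isopropyl-2,4,5-trimethoxyphenyl)ethyl]-3,3-dimethylpent-4-ynoyl]-1,3-oxazolidin-2-one | O=C1OC[C@@H](Cc2ccccc2)N1C(=O)[C@@H](CCc1cc(OC)c(OC)c(C(C)C)c1OC)C(C)(C)C#C | intermediate
19 | (2S)-2-[2-(3-isopropyl-2,4,5-trimethoxyphenyl)ethyl]-3,3-dimethylpent-4-ynoic acid | OC(=O)[C@@H](CCc1cc(OC)c(OC)c(C(C)C)c1OC)C(C)(C)C#C | intermediate
20 | (3S)-3-[2-(3-isopropyl-2,4,5-trimethoxyphenyl)ethyl]-4,4-dimethylhex-5-yn-2-one | CC(=O)[C@@H](CCc1cc(OC)c(OC)c(C(C)C)c1OC)C(C)(C)C#C | intermediate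
21 | (4R)-4-[2-(3-isopropyl-2,4,5-trimethoxyphenyl)ethyl]-3,3,5-trimethylhex-5-en-1-yne | C=C(C)[C@@H](CCc1cc(OC)c(OC)c(C(C)C)c1OC)C(C)(C)C#C | intermediate
22 | (5S,10S)-11,12,14-trimethoxyabieta-2,8,11,13-tetraene (trans A/B, 10β-methyl, 5α-H) | COc1c2c(c(OC)c(OC)c1C(C)C)[C@@]1(C)CC=CC(C)(C)[C@@H]1CC2 | intermediate
23 | (5S,10S)-11,12,14-trimethoxyabieta-8,11,13-triene | COc1c2c(c(OC)c(OC)c1C(C)C)[C@@]1(C)CCCC(C)(C)[C@@H]1CC2 | intermediate
24 | (5S,10S)-11,12,14-trimethoxyabieta-6,8,11,13-tetraene | COc1c2c(c(OC)c(OC)c1C(C)C)[C@@]1(C)CCCC(C)(C)[C@@H]1C=C2 | intermediate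
25 | (4aS,9R,9aS)-9-(dimethoxymethyl)-7-isopropyl-5,6,8-trimethoxy-1,1,4a-trimethyl-2,3,4,4a,9,9a-hexahydro-1H-fluorene (acetal on the α-face, cis to H-9a) | COc1c2c(c(OC)c(OC)c1C(C)C)[C@@]1(C)CCCC(C)(C)[C@@H]1[C@H]2C(OC)OC | intermediate
26 | (4aS,9R,9aS)-7-isopropyl-5,6,8-trimethoxy-1,1,4a-trimethyl-2,3,4,4a,9,9a-hexahydro-1H-fluorene-9-carbaldehyde | COc1c2c(c(OC)c(OC)c1C(C)C)[C@@]1(C)CCCC(C)(C)[C@@H]1[C@H]2C=O | intermediate
27 | potassium enolate of 26 | COc1c2c(c(OC)c(OC)c1C(C)C)[C@@]1(C)CCCC(C)(C)[C@@H]1C2=CO[K] | intermediate (not isolated)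
28 | (4aS,9R,9aS)-9-hydroxy-7-isopropyl-5,6,8-trimethoxy-1,1,4a-trimethyl-2,3,4,4a,9,9a-hexahydro-1H-fluorene-9-carbaldehyde (OH α, CHO β) | COc1c2c(c(OC)c(OC)c1C(C)C)[C@@]1(C)CCCC(C)(C)[C@@H]1[C@]2(O)C=O | intermediate
29 | (4aS,9R,9aS)-9-hydroxy-7-isopropyl-6-methoxy-1,1,4a-trimethyl-5,8-dioxo-2,3,4,4a,5,8,9,9a-octahydro-1H-fluorene-9-carbaldehyde | O=C1C2=C(C(=O)C(OC)=C1C(C)C)[C@@]1(C)CCCC(C)(C)[C@@H]1[C@]2(O)C=O | intermediate
30 | (4aS,9R,9aS)-6,9-dihydroxy-7-isopropyl-1,1,4a-trimethyl-5,8-dioxo-2,3,4,4a,5,8,9,9a-octahydro-1H-fluorene-9-carbaldehyde | O=C1C2=C(C(=O)C(O)=C1C(C)C)[C@@]1(C)CCCC(C)(C)[C@@H]1[C@]2(O)C=O | intermediate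
31 | 4-epi-trans-communic acid, (1R,4aR,5S,8aR)-1,4a-dimethyl-6-methylidene-5-[(2E)-3-methylpenta-2,4-dien-1-yl]decahydronaphthalene-1-carboxylic acid | C=C1CC[C@@H]2[C@](C)(CCC[C@@]2(C)C(=O)O)[C@H]1C/C=C(\C)C=C | starting material
32 | CNP0124601.1 | C=C1CC[C@@H]2[C@](C)(CCC[C@@]2(C)C(=O)O)[C@H]1C/C=C(\C)[C@@H]1C[C@@]23C(=O)[C@]1(C(C)C)C(=O)C(O)=C2[C@@]1(C)CCCC(C)(C)[C@@H]1[C@]3(O)C=O | target

**Step count and risks**

Total steps: 19. Longest linear sequence: 17 steps (steps 1–3, 5, 7–19) from 1,2,4-trimethoxybenzene.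

Steps most likely to fail:

1. Step 19. The union may be diverted by Diels–Alder addition of the s-cis diene across a quinone C=C bond, by attack of the exocyclic C8′ methylene of 31, or by Lewis-acid-induced α-ketol ring expansion of the hydroxy aldehyde. The fallback sets out from 30. O-Alkylation of its vinylogous acid with 4-methoxybenzyl chloride and Ag2O in CH2Cl2 should give (4aS,9R,9aS)-9-hydroxy-7-isopropyl-6-[(4-methoxybenzyl)oxy]-1,1,4a-trimethyl-5,8-dioxo-2,3,4,4a,5,8,9,9a-octahydro-1H-fluorene-9-carbaldehyde F4. This 2-alkoxy-1,4-quinone is then combined with 31 under TiCl4/Ti(OiPr)4 in CH2Cl2 at −78 °C. Bidentate titanium binding at O11/O12 fixes the pentadienyl cation, and the closing step expels the 4-methoxybenzyl cation, so the (5+2) closure cannot revert. This returns to the route at 32.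

2. Step 11. The cascade may close through the conformer with the arylethyl arm in the alkene plane (cis A/B junction), or the gold carbenoid may undergo an alkyl shift instead of arene capture. The fallback sets out from 21. Anti-Markovnikov hydration of the alkyne (dicyclohexylborane, THF, 0 °C; then NaBO3) should give (4R)-4-[2-(3-isopropyl-2,4,5-trimethoxyphenyl)ethyl]-3,3,5-trimethylhex-5-enal F1. A carbonyl-initiated Prins cyclisation with Friedel–Crafts termination (Me2AlCl, CH2Cl2, −78 to 0 °C, then brief CF3SO3H to close any ene-type alkenes) should give 11,12,14-trimethoxyabieta-8,11,13-trien-2-ol F2, the free C10 cation being captured with the classical preference for the trans junction. Conversion to O-(11,12,14-trimethoxyabieta-8,11,13-trien-2-yl) S-methyl carbonodithioate F3 (NaH, CS2, MeI) and Barton–McCombie deoxygenation (Bu3SnH, AIBN, toluene, 110 °C) returns to the route at 23.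

3. Step 14. Hydride rather than aryl migration (giving a 6-ketone) or oxidation of the electron-rich arene by trivalent iodine may take over.

**Further compounds**

F1 | step 11 | (4R)-4-[2-(3-isopropyl-2,4,5-trimethoxyphenyl)ethyl]-3,3,5-trimethylhex-5-enal | C=C(C)[C@@H](CCc1cc(OC)c(OC)c(C(C)C)c1OC)C(C)(C)CC=O
F2 | step 11 | 11,12,14-trimethoxyabieta-8,11,13-trien-2-ol (C2 epimers) | COc1c2c(c(OC)c(OC)c1C(C)C)[C@@]1(C)CC(O)CC(C)(C)[C@@H]1CC2
F3 | step 11 | O-(11,12,14-trimethoxyabieta-8,11,13-trien-2-yl) S-methyl carbonodithioate | COc1c2c(c(OC)c(OC)c1C(C)C)[C@@]1(C)CC(OC(=S)SC)CC(C)(C)[C@@H]1CC2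
F4 | step 19 | (4aS,9R,9aS)-9-hydroxy-7-isopropyl-6-[(4-methoxybenzyl)oxy]-1,1,4a-trimethyl-5,8-dioxo-2,3,4,4a,5,8,9,9a-octahydro-1H-fluorene-9-carbaldehyde | O=C1C2=C(C(=O)C(OCc3ccc(OC)cc3)=C1C(C)C)[C@@]1(C)CCCC(C)(C)[C@@H]1[C@]2(O)C=O
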